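**Plan**
- Retrosynthesis: the three MOM ethers come off last. The C3–C4 bond of the pyranone (ring C) is then cut by a retro-hydroacylation, which also removes the C2 stereocentre and leaves an achiral aryl 1-arylvinyl ether of a salicylaldehyde.
- Enabling feature: C4 is a carbonyl carbon on ring A ortho to the ring oxygen O1, C3 is an unsubstituted CH2, and C2 carries H, O1 and ring B. The unit H–C2–C3–C4(=O) is therefore the retron of a formyl C–H addition across an enol ether O1–C2(aryl)=C3H2.
- The enol ether C2=C3 is cut back to an aryl ester (ester methylenation). This divides the molecule at O1–C2 into a C-prenylated phloroglucinaldehyde (ring A) and a chromene carboxylic acid (ring B with its fused pyran).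
- Forward: the pyran is built on methyl 3,4-dihydroxybenzoate by a propargyl ether Claisen/electrocyclisation cascade, and the ring B prenyl by Claisen shift of a 1,1-dimethylallyl ether. The two halves are then joined as an ester, the ester is methylenated, ring C is closed by rhodium-catalysed 6-endo hydroacylation, and the MOM groups are removed.
- Stereochemistry: the single stereocentre (2S) is created in the ring-closing step by the chiral bisphosphine on rhodium. The only later step is acidic, so base-induced ring opening to the chalcone cannot scramble it.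

Key step: step 15

Assumption: the sense of induction in step 15 cannot be derived with certainty from the analogies; the ligand antipode is chosen so that the 2S product is formed.

**Route**

Step 1
Reactants: 1 2,4,6-trihydroxybenzaldehyde; 2 1-bromo-3-methylbut-2-ene (prenyl bromide)
Product: 3 2,4,6-trihydroxy-3-(3-methylbut-2-en-1-yl)benzaldehyde
Conditions: 2 (1.0 equiv), DBU, THF, 0 °C to rt
Reagents that add atoms: none
Why: C-alkylation of the ambident phloroglucinol-type phenoxide by the allylic bromide is the usual entry to mono-C-prenyl acylphloroglucinols, and the two free ring carbons of 1 are equivalent so only one mono-C-prenyl isomer can form.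

Step 2
Reactants: 3 2,4,6-trihydroxy-3-(3-methylbut-2-en-1-yl)benzaldehyde
Product: 4 2-hydroxy-4,6-bis(methoxymethoxy)-3-(3-methylbut-2-en-1-yl)benzaldehyde
Conditions: MOMCl (2.1 equiv), i-Pr2NEt, CH2Cl2, 0 °C
Reagents that add atoms: chloromethyl methyl ether, COCCl
Why: Williamson-type acetalisation should take the unchelated 4-OH and the less hindered 6-OH and leave the 2-OH, which is hydrogen-bonded to the aldehyde and flanked by the prenyl group.

Step 3
Reactants: 5 methyl 3,4-dihydroxybenzoate; 6 3-chloro-3-methylbut-1-yne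
Product: 7 methyl 3-hydroxy-4-[(2-methylbut-3-yn-2-yl)oxy]benzoate
Conditions: 6 (1.2 equiv), K2CO3 (1.0 equiv), KI (cat.), acetone, reflux
Reagents that add atoms: none
Why: Williamson etherification with one equivalent of base should occur at the 4-OH, which is para to the ester and the more acidic of the two hydroxyls.

Step 4
Reactants: 7 methyl 3-hydroxy-4-[(2-methylbut-3-yn-2-yl)oxy]benzoate
Product: 10 methyl 8-hydroxy-2,2-dimethyl-2H-chromene-6-carboxylate, via allenylphenol 8 (not isolated), via ortho-quinone methide 9 (not isolated)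
Conditions: PhNEt2, 190 °C
Reagents that add atoms: none
Why: Aryl propargyl ether Claisen rearrangement to the only free ortho carbon, followed by [1,5]-hydrogen shift and oxa-6π electrocyclisation, is the standard thermal route to 2,2-dimethyl-2H-chromenes.

Step 5
Reactants: 10 methyl 8-hydroxy-2,2-dimethyl-2H-chromene-6-carboxylate; 6 3-chloro-3-methylbut-1-yne
Product: 11 methyl 2,2-dimethyl-8-[(2-methylbut-3-yn-2-yl)oxy]-2H-chromene-6-carboxylate
Conditions: 6 (1.5 equiv), DBU, CuCl2·2H2O (cat.), MeCN, 0 °C to rt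
Reagents that add atoms: none
Why: Copper-catalysed O-alkylation of phenols with tertiary propargylic chlorides proceeds through a copper acetylide-stabilised cation and tolerates hindered phenols.

Step 6
Reactants: 11 methyl 2,2-dimethyl-8-[(2-methylbut-3-yn-2-yl)oxy]-2H-chromene-6-carboxylate
Product: 12 methyl 2,2-dimethyl-8-[(2-methylbut-3-en-2-yl)oxy]-2H-chromene-6-carboxylate
Conditions: H2 (1 atm, 1 equiv), Pd/CaCO3 poisoned with Pb(OAc)2, quinoline, EtOAc, rt
Reagents that add atoms: none
Why: Lindlar semihydrogenation reduces the terminal alkyne far faster than the cis-disubstituted styrenic chromene alkene, so stopping at one equivalent of hydrogen should give the 1,1-dimethylallyl ether.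

Step 7
Reactants: 12 methyl 2,2-dimethyl-8-[(2-methylbut-3-en-2-yl)oxy]-2H-chromene-6-carboxylate
Product: 14 methyl 8-hydroxy-2,2-dimethyl-7-(3-methylbut-2-en-1-yl)-2H-chromene-6-carboxylate, via Claisen dienone 13 (not isolated)
Conditions: PhNEt2, 130 °C
Reagents that add atoms: none
Why: Aromatic Claisen rearrangement of a 1,1-dimethylallyl aryl ether inverts the allyl unit in the [3,3] shift and so delivers the linear prenyl group to C7, the only free ortho carbon, after which the dienone tautomerises to the phenol.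

Step 8
Reactants: 14 methyl 8-hydroxy-2,2-dimethyl-7-(3-methylbut-2-en-1-yl)-2H-chromene-6-carboxylate
Product: 15 methyl 8-(methoxymethoxy)-2,2-dimethyl-7-(3-methylbut-2-en-1-yl)-2H-chromene-6-carboxylate
Conditions: MOMCl, i-Pr2NEt, CH2Cl2, 0 °C to 40 °C
Reagents that add atoms: chloromethyl methyl ether, COCCl
Why: Standard MOM acetal formation masks the only free phenol, which would otherwise compete in the acylation of step 10 and consume the titanium reagent of step 12.

Step 9
Reactants: 15 methyl 8-(methoxymethoxy)-2,2-dimethyl-7-(3-methylbut-2-en-1-yl)-2H-chromene-6-carboxylate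
Product: 16 8-(methoxymethoxy)-2,2-dimethyl-7-(3-methylbut-2-en-1-yl)-2H-chromene-6-carboxylic acid
Conditions: LiOH·H2O, THF/MeOH/H2O, 50 °C; then 1 M HCl to pH 4, 0 °C
Reagents that add atoms: lithium hydroxide, [Li+].[OH-]
Why: Saponification of the methyl ester by acyl–oxygen cleavage leaves the base-stable MOM acetal, prenyl group and chromene untouched, and a brief cold acidification to pH 4 should not cleave the acetal.

Step 10
Reactants: 16 8-(methoxymethoxy)-2,2-dimethyl-7-(3-methylbut-2-en-1-yl)-2H-chromene-6-carboxylic acid; 4 2-hydroxy-4,6-bis(methoxymethoxy)-3-(3-methylbut-2-en-1-yl)benzaldehyde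
Product: 18 2-formyl-3,5-bis(methoxymethoxy)-6-(3-methylbut-2-en-1-yl)phenyl 8-(methoxymethoxy)-2,2-dimethyl-7-(3-methylbut-2-en-1-yl)-2H-chromene-6-carboxylate, via acid chloride 17 (not isolated)
Conditions: 16, 1-chloro-N,N,2-trimethylprop-1-en-1-amine, CH2Cl2, 0 °C to rt; then 4, Et3N, DMAP (cat.), 0 °C to rt
Reagents that add atoms: none
Why: The chloroenamine makes the acid chloride without releasing acid (so the MOM acetals survive), and DMAP-catalysed acylation is forceful enough for the hindered, hydrogen-bonded phenol.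

Step 11
Reactants: 18 2-formyl-3,5-bis(methoxymethoxy)-6-(3-methylbut-2-en-1-yl)phenyl 8-(methoxymethoxy)-2,2-dimethyl-7-(3-methylbut-2-en-1-yl)-2H-chromene-6-carboxylate
Product: 19 3,5-bis(methoxymethoxy)-6-(3-methylbut-2-en-1-yl)-2-{[(triethylsilyl)oxy]methyl}phenyl 8-(methoxymethoxy)-2,2-dimethyl-7-(3-methylbut-2-en-1-yl)-2H-chromene-6-carboxylate
Conditions: Et3SiH (1.5 equiv), RhCl(PPh3)3 (cat.), toluene, rt to 50 °C
Reagents that add atoms: triethylsilane, CC[SiH](CC)CC
Why: Rhodium-catalysed carbonyl hydrosilylation masks the aldehyde against the titanium methylidene and gives the silyl ether without a free alkoxide, so no acyl transfer from the neighbouring aryl ester can occur, while trisubstituted and styrenic alkenes react much more slowly than an aldehyde.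

Step 12
Reactants: 19 3,5-bis(methoxymethoxy)-6-(3-methylbut-2-en-1-yl)-2-{[(triethylsilyl)oxy]methyl}phenyl 8-(methoxymethoxy)-2,2-dimethyl-7-(3-methylbut-2-en-1-yl)-2H-chromene-6-carboxylate
Product: 20 triethyl{[2-({1-[8-(methoxymethoxy)-2,2-dimethyl-7-(3-methylbut-2-en-1-yl)-2H-chromen-6-yl]ethenyl}oxy)-4,6-bis(methoxymethoxy)-3-(3-methylbut-2-en-1-yl)phenyl]methoxy}silane
Conditions: Cp2Ti(CH2)(Cl)AlMe2 (1.5 equiv), pyridine (cat.), THF/toluene, −40 °C to rt; aq NaOH quench; basic Al2O3
Reagents that add atoms: Tebbe reagent Cp2Ti(CH2)(Cl)AlMe2, C[Al-]1(C)C[Ti](C2C=CC=C2)(C2C=CC=C2)[Cl+]1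
Why: Tebbe methylenation converts aryl benzoates into aryl 1-arylvinyl ethers through [2+2] addition of the titanium methylidene to the ester carbonyl and collapse of the oxatitanacyclobutane, and silyl ether, MOM acetals and hindered alkenes are inert to it.

Step 13
Reactants: 20 triethyl{[2-({1-[8-(methoxymethoxy)-2,2-dimethyl-7-(3-methylbut-2-en-1-yl)-2H-chromen-6-yl]ethenyl}oxy)-4,6-bis(methoxymethoxy)-3-(3-methylbut-2-en-1-yl)phenyl]methoxy}silane
Product: 21 [2-({1-[8-(methoxymethoxy)-2,2-dimethyl-7-(3-methylbut-2-en-1-yl)-2H-chromen-6-yl]ethenyl}oxy)-4,6-bis(methoxymethoxy)-3-(3-methylbut-2-en-1-yl)phenyl]methanol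
Conditions: Bu4NF (1.1 equiv), THF, 0 °C
Reagents that add atoms: none
Why: Fluoride-induced desilylation is basic rather than acidic, so the acid-labile enol ether and MOM acetals survive, and no ester remains to be attacked by the alkoxide.

Step 14
Reactants: 21 [2-({1-[8-(methoxymethoxy)-2,2-dimethyl-7-(3-methylbut-2-en-1-yl)-2H-chromen-6-yl]ethenyl}oxy)-4,6-bis(methoxymethoxy)-3-(3-methylbut-2-en-1-yl)phenyl]methanol
Product: 22 2-({1-[8-(methoxymethoxy)-2,2-dimethyl-7-(3-methylbut-2-en-1-yl)-2H-chromen-6-yl]ethenyl}oxy)-4,6-bis(methoxymethoxy)-3-(3-methylbut-2-en-1-yl)benzaldehyde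
Conditions: activated MnO2 (excess), CH2Cl2, rt
Reagents that add atoms: none
Why: MnO2 oxidises electron-rich benzylic alcohols to aldehydes under neutral heterogeneous conditions that leave the enol ether, the acetals and the alkenes alone.

Step 15
Reactants: 22 2-({1-[8-(methoxymethoxy)-2,2-dimethyl-7-(3-methylbut-2-en-1-yl)-2H-chromen-6-yl]ethenyl}oxy)-4,6-bis(methoxymethoxy)-3-(3-methylbut-2-en-1-yl)benzaldehyde
Product: 23 (2S)-5,7-bis(methoxymethoxy)-2-[8-(methoxymethoxy)-2,2-dimethyl-7-(3-methylbut-2-en-1-yl)-2H-chromen-6-yl]-8-(3-methylbut-2-en-1-yl)-2,3-dihydro-4H-chromen-4-one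
Conditions: [Rh(cod)Cl]2 (2.5 mol%), DTBM-SEGPHOS (5.5 mol%, the antipode that gives 2S), NaB[3,5-(CF3)2C6H3]4 (5 mol%), 1,4-dioxane, 60 °C
Reagents that add atoms: none
Why: Proposed new method: the cationic bisphosphine complex of monovalent rhodium should insert into the formyl C–H bond of 22 to give an acyl hydride of trivalent rhodium, the tethered enol ether C2=C3 should insert into Rh–H with hydrogen going to C2 and rhodium to the terminal C3, and C–C reductive elimination from the seven-membered acyl(alkyl)rhodacycle should form the C3–C4 bond. The closest known reaction type is the enantioselective rhodium-catalysed endo hydroacylation of 1,1-disubstituted alkenes held ortho to an aromatic aldehyde (2-vinylbenzaldehydes to 3-substituted indanones, ortho-allylbenzaldehydes to 3-substituted tetralones, N-vinylindole-2-carbaldehydes to bicyclic ketones), whereas an aryl 1-arylvinyl ether with oxygen in the tether has not been shown. Ring C closes in the 6-endo-trig mode, because the 5-exo alternative would need reductive elimination at a fully substituted carbon bearing oxygen and aryl to make a quaternary benzofuranone, and the hydride insertion leading to it is reversible. The C2 stereocentre is set by catalyst control, the C2-symmetric bisphosphine on rhodium distinguishing the enantiotopic faces of the enol ether when hydride is transferred to C2. The step needs chemoselectivity for the enol ether over the other alkenes, for hydroacylation over decarbonylation and over thermal rearrangement: the prenyl groups are trisubstituted, the chromene alkene cannot reach the acyl rhodium centre in a small ring, the short ortho tether favours insertion over CO loss, and both ortho positions of the aryloxy ring are blocked so that no aromatic Claisen shift of the aryl vinyl ether can compete.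

Step 16
Reactants: 23 (2S)-5,7-bis(methoxymethoxy)-2-[8-(methoxymethoxy)-2,2-dimethyl-7-(3-methylbut-2-en-1-yl)-2H-chromen-6-yl]-8-(3-methylbut-2-en-1-yl)-2,3-dihydro-4H-chromen-4-one
Product: 24 (2S)-5,7-dihydroxy-2-[8-hydroxy-2,2-dimethyl-7-(3-methylbut-2-en-1-yl)-2H-chromen-6-yl]-8-(3-methylbut-2-en-1-yl)-2,3-dihydro-4H-chromen-4-one
Conditions: 3 M aq HCl, MeOH, 45 °C
Reagents that add atoms: none
Why: Acid-catalysed transacetalisation to methanol removes all three MOM groups under conditions commonly used for prenylated flavanones, and because no base is present the flavanone cannot open to the chalcone, so C2 should keep its configuration.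

**Compound list**

1 | 2,4,6-trihydroxybenzaldehyde | O=Cc1c(O)cc(O)cc1O | starting material
2 | 1-bromo-3-methylbut-2-ene | CC(C)=CCBr | starting material
3 | 2,4,6-trihydroxy-3-(3-methylbut-2-en-1-yl)benzaldehyde | CC(C)=CCc1c(O)cc(O)c(C=O)c1O | intermediate
4 | 2-hydroxy-4,6-bis(methoxymethoxy)-3-(3-methylbut-2-en-1-yl)benzaldehyde | CC(C)=CCc1c(O)c(C=O)c(OCOC)cc1OCOC | intermediate
5 | methyl 3,4-dihydroxybenzoate | COC(=O)c1ccc(O)c(O)c1 | starting material
6 | 3-chloro-3-methylbut-1-yne | C#CC(C)(C)Cl | starting material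
7 | methyl 3-hydroxy-4-[(2-methylbut-3-yn-2-yl)oxy]benzoate | COC(=O)c1ccc(OC(C)(C)C#C)c(O)c1 | intermediate
8 | methyl 3,4-dihydroxy-5-(3-methylbuta-1,2-dien-1-yl)benzoate (allenylphenol) | COC(=O)c1cc(O)c(O)c(C=C=C(C)C)c1 | intermediate
9 | methyl 5-hydroxy-3-(3-methylbut-2-en-1-ylidene)-4-oxocyclohexa-1,5-diene-1-carboxylate (ortho-quinone methide) | COC(=O)C1=CC(=CC=C(C)C)C(=O)C(O)=C1 | intermediate
10 | methyl 8-hydroxy-2,2-dimethyl-2H-chromene-6-carboxylate | COC(=O)c1cc(O)c2OC(C)(C)C=Cc2c1 | intermediate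
11 | methyl 2,2-dimethyl-8-[(2-methylbut-3-yn-2-yl)oxy]-2H-chromene-6-carboxylate | COC(=O)c1cc(OC(C)(C)C#C)c2OC(C)(C)C=Cc2c1 | intermediate
12 | methyl 2,2-dimethyl-8-[(2-methylbut-3-en-2-yl)oxy]-2H-chromene-6-carboxylate | COC(=O)c1cc(OC(C)(C)C=C)c2OC(C)(C)C=Cc2c1 | intermediate
13 | methyl 2,2-dimethyl-7-(3-methylbut-2-en-1-yl)-8-oxo-7,8-dihydro-2H-chromene-6-carboxylate (Claisen dienone) | COC(=O)C1=CC2=C(OC(C)(C)C=C2)C(=O)C1CC=C(C)C | intermediate
14 | methyl 8-hydroxy-2,2-dimethyl-7-(3-methylbut-2-en-1-yl)-2H-chromene-6-carboxylate | COC(=O)c1cc2C=CC(C)(C)Oc2c(O)c1CC=C(C)C | intermediate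
15 | methyl 8-(methoxymethoxy)-2,2-dimethyl-7-(3-methylbut-2-en-1-yl)-2H-chromene-6-carboxylate | COCOc1c(CC=C(C)C)c(C(=O)OC)cc2C=CC(C)(C)Oc12 | intermediate
16 | 8-(methoxymethoxy)-2,2-dimethyl-7-(3-methylbut-2-en-1-yl)-2H-chromene-6-carboxylic acid | COCOc1c(CC=C(C)C)c(C(O)=O)cc2C=CC(C)(C)Oc12 | intermediate
17 | 8-(methoxymethoxy)-2,2-dimethyl-7-(3-methylbut-2-en-1-yl)-2H-chromene-6-carbonyl chloride | COCOc1c(CC=C(C)C)c(C(Cl)=O)cc2C=CC(C)(C)Oc12 | intermediate
18 | 2-formyl-3,5-bis(methoxymethoxy)-6-(3-methylbut-2-en-1-yl)phenyl 8-(methoxymethoxy)-2,2-dimethyl-7-(3-methylbut-2-en-1-yl)-2H-chromene-6-carboxylate | CC(C)=CCc1c(OC(=O)c2cc3C=CC(C)(C)Oc3c(OCOC)c2CC=C(C)C)c(C=O)c(OCOC)cc1OCOC | intermediate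
19 | 3,5-bis(methoxymethoxy)-6-(3-methylbut-2-en-1-yl)-2-{[(triethylsilyl)oxy]methyl}phenyl 8-(methoxymethoxy)-2,2-dimethyl-7-(3-methylbut-2-en-1-yl)-2H-chromene-6-carboxylate | CC(C)=CCc1c(OC(=O)c2cc3C=CC(C)(C)Oc3c(OCOC)c2CC=C(C)C)c(CO[Si](CC)(CC)CC)c(OCOC)cc1OCOC | intermediate
20 | triethyl{[2-({1-[8-(methoxymethoxy)-2,2-dimethyl-7-(3-methylbut-2-en-1-yl)-2H-chromen-6-yl]ethenyl}oxy)-4,6-bis(methoxymethoxy)-3-(3-methylbut-2-en-1-yl)phenyl]methoxy}silane | CC(C)=CCc1c(OC(=C)c2cc3C=CC(C)(C)Oc3c(OCOC)c2CC=C(C)C)c(CO[Si](CC)(CC)CC)c(OCOC)cc1OCOC | intermediate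
21 | [2-({1-[8-(methoxymethoxy)-2,2-dimethyl-7-(3-methylbut-2-en-1-yl)-2H-chromen-6-yl]ethenyl}oxy)-4,6-bis(methoxymethoxy)-3-(3-methylbut-2-en-1-yl)phenyl]methanol | CC(C)=CCc1c(OC(=C)c2cc3C=CC(C)(C)Oc3c(OCOC)c2CC=C(C)C)c(CO)c(OCOC)cc1OCOC | intermediate
22 | 2-({1-[8-(methoxymethoxy)-2,2-dimethyl-7-(3-methylbut-2-en-1-yl)-2H-chromen-6-yl]ethenyl}oxy)-4,6-bis(methoxymethoxy)-3-(3-methylbut-2-en-1-yl)benzaldehyde | CC(C)=CCc1c(OC(=C)c2cc3C=CC(C)(C)Oc3c(OCOC)c2CC=C(C)C)c(C=O)c(OCOC)cc1OCOC | intermediate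
23 | (2S)-5,7-bis(methoxymethoxy)-2-[8-(methoxymethoxy)-2,2-dimethyl-7-(3-methylbut-2-en-1-yl)-2H-chromen-6-yl]-8-(3-methylbut-2-en-1-yl)-2,3-dihydro-4H-chromen-4-one | CC(C)=CCc1c([C@@H]2CC(=O)c3c(OCOC)cc(OCOC)c(CC=C(C)C)c3O2)cc2c(c1OCOC)OC(C)(C)C=C2 | intermediate
24 | (2S)-5,7-dihydroxy-2-[8-hydroxy-2,2-dimethyl-7-(3-methylbut-2-en-1-yl)-2H-chromen-6-yl]-8-(3-methylbut-2-en-1-yl)-2,3-dihydro-4H-chromen-4-one | CC(C)=CCc1c([C@@H]2CC(=O)c3c(O)cc(O)c(CC=C(C)C)c3O2)cc2c(c1O)OC(C)(C)C=C2 | target

**Totals and risks**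

Total step count: 16. Longest linear sequence: 14 steps (steps 3 to 16, from methyl 3,4-dihydroxybenzoate 5).

Steps most likely to fail:

1. Step 15. The hindered, electron-rich aldehyde may lose CO at rhodium and poison the catalyst, the enol ether flanked by an ortho-prenyl aryl group may insert too slowly, or the two alkene faces may be poorly distinguished. The fallback uses known chemistry, sets out from 4 and 15 and comes back at 23; it closes ring C at O1–C2 instead. MeMgBr (THF, −78 °C to 0 °C) should add to aldehyde 4 to give 1-[2-hydroxy-4,6-bis(methoxymethoxy)-3-(3-methylbut-2-en-1-yl)phenyl]ethan-1-ol F1, and MnO2 (CH2Cl2) should oxidise this to 1-[2-hydroxy-4,6-bis(methoxymethoxy)-3-(3-methylbut-2-en-1-yl)phenyl]ethan-1-one F2. Ester 15 is reduced with i-Bu2AlH (CH2Cl2, −78 °C) to [8-(methoxymethoxy)-2,2-dimethyl-7-(3-methylbut-2-en-1-yl)-2H-chromen-6-yl]methanol F3 and oxidised with MnO2 to 8-(methoxymethoxy)-2,2-dimethyl-7-(3-methylbut-2-en-1-yl)-2H-chromene-6-carbaldehyde F4. Claisen–Schmidt condensation of F2 with F4 (KOH, EtOH/H2O, rt) should give (2E)-1-[2-hydroxy-4,6-bis(methoxymethoxy)-3-(3-methylbut-2-en-1-yl)phenyl]-3-[8-(methoxymethoxy)-2,2-dimethyl-7-(3-methylbut-2-en-1-yl)-2H-chromen-6-yl]prop-2-en-1-one F5. Intramolecular oxa-Michael addition (NaOAc, EtOH, reflux) should then give racemic 5,7-bis(methoxymethoxy)-2-[8-(methoxymethoxy)-2,2-dimethyl-7-(3-methylbut-2-en-1-yl)-2H-chromen-6-yl]-8-(3-methylbut-2-en-1-yl)-2,3-dihydro-4H-chromen-4-one F6. Preparative HPLC on an amylose tris(3,5-dimethylphenylcarbamate) phase should deliver the 2S enantiomer 23.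

2. Step 12. Methylenation of an aryl ester hindered on both sides may stall, and the electron-rich enol ether may hydrolyse on contact with the aluminium residues or with silica during isolation. The fallback sets out from 16 and 4 and comes back at 22; it makes the O1–C2 bond by cross-coupling and bypasses steps 10, 11, 13 and 14. Acid 16 with MeLi (2.2 equiv, THF, 0 °C) should give 1-[8-(methoxymethoxy)-2,2-dimethyl-7-(3-methylbut-2-en-1-yl)-2H-chromen-6-yl]ethan-1-one F7. Enolisation and triflation (KN(SiMe3)2, PhNTf2, THF, −78 °C) should give 1-[8-(methoxymethoxy)-2,2-dimethyl-7-(3-methylbut-2-en-1-yl)-2H-chromen-6-yl]ethenyl trifluoromethanesulfonate F8. C–O coupling of F8 with phenol 4 (Pd2(dba)3, 2-(di-tert-butylphosphino)biphenyl, K3PO4, toluene, 80 °C), catalysed by zerovalent palladium, should give 22 directly. This coupling is itself exposed to base-induced loss of triflate to the arylalkyne and to the low nucleophilicity of the chelated phenol.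

3. Step 1. O-alkylation and multiple C-alkylation of the phloroglucinol core may outrun mono-C-prenylation, and step 2 then rests on a selectivity between two ortho hydroxyls. The fallback sets out from 1 and comes back at 4; it fixes the regiochemistry by a Claisen shift. Bis-acetalisation of 1 (MOMCl 2.0 equiv, i-Pr2NEt, CH2Cl2, 0 °C) should leave the chelated hydroxyl and give 2-hydroxy-4,6-bis(methoxymethoxy)benzaldehyde F9. Alkylation with 6 (DBU, CuCl2·2H2O cat., MeCN) should give 2,4-bis(methoxymethoxy)-6-[(2-methylbut-3-yn-2-yl)oxy]benzaldehyde F10, and Lindlar semihydrogenation (H2, Pd/CaCO3 poisoned with Pb(OAc)2, quinoline) should give 2,4-bis(methoxymethoxy)-6-[(2-methylbut-3-en-2-yl)oxy]benzaldehyde F11. Aromatic Claisen rearrangement (PhNEt2, 130 °C) to the only free ortho carbon should then give 4.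

Further compounds
F1 | step 15 | 1-[2-hydroxy-4,6-bis(methoxymethoxy)-3-(3-methylbut-2-en-1-yl)phenyl]ethan-1-ol | CC(O)c1c(O)c(CC=C(C)C)c(OCOC)cc1OCOC
F2 | step 15 | 1-[2-hydroxy-4,6-bis(methoxymethoxy)-3-(3-methylbut-2-en-1-yl)phenyl]ethan-1-one | CC(=O)c1c(O)c(CC=C(C)C)c(OCOC)cc1OCOC
F3 | step 15 | [8-(methoxymethoxy)-2,2-dimethyl-7-(3-methylbut-2-en-1-yl)-2H-chromen-6-yl]methanol | COCOc1c(CC=C(C)C)c(CO)cc2C=CC(C)(C)Oc12
F4 | step 15 | 8-(methoxymethoxy)-2,2-dimethyl-7-(3-methylbut-2-en-1-yl)-2H-chromene-6-carbaldehyde | COCOc1c(CC=C(C)C)c(C=O)cc2C=CC(C)(C)Oc12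
F5 | step 15 | (2E)-1-[2-hydroxy-4,6-bis(methoxymethoxy)-3-(3-methylbut-2-en-1-yl)phenyl]-3-[8-(methoxymethoxy)-2,2-dimethyl-7-(3-methylbut-2-en-1-yl)-2H-chromen-6-yl]prop-2-en-1-one | CC(C)=CCc1c(O)c(C(=O)/C=C/c2cc3C=CC(C)(C)Oc3c(OCOC)c2CC=C(C)C)c(OCOC)cc1OCOC
F6 | step 15 | racemic 5,7-bis(methoxymethoxy)-2-[8-(methoxymethoxy)-2,2-dimethyl-7-(3-methylbut-2-en-1-yl)-2H-chromen-6-yl]-8-(3-methylbut-2-en-1-yl)-2,3-dihydro-4H-chromen-4-one | CC(C)=CCc1c(C2CC(=O)c3c(OCOC)cc(OCOC)c(CC=C(C)C)c3O2)cc2c(c1OCOC)OC(C)(C)C=C2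
F7 | step 12 | 1-[8-(methoxymethoxy)-2,2-dimethyl-7-(3-methylbut-2-en-1-yl)-2H-chromen-6-yl]ethan-1-one | COCOc1c(CC=C(C)C)c(C(C)=O)cc2C=CC(C)(C)Oc12
F8 | step 12 | 1-[8-(methoxymethoxy)-2,2-dimethyl-7-(3-methylbut-2-en-1-yl)-2H-chromen-6-yl]ethenyl trifluoromethanesulfonate | COCOc1c(CC=C(C)C)c(C(=C)OS(=O)(=O)C(F)(F)F)cc2C=CC(C)(C)Oc12
F9 | step 1 | 2-hydroxy-4,6-bis(methoxymethoxy)benzaldehyde | O=Cc1c(O)cc(OCOC)cc1OCOC
F10 | step 1 | 2,4-bis(methoxymethoxy)-6-[(2-methylbut-3-yn-2-yl)oxy]benzaldehyde | O=Cc1c(OC(C)(C)C#C)cc(OCOC)cc1OCOC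
F11 | step 1 | 2,4-bis(methoxymethoxy)-6-[(2-methylbut-3-en-2-yl)oxy]benzaldehyde | O=Cc1c(OC(C)(C)C=C)cc(OCOC)cc1OCOC
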